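The ratio of added ligand between each new flask and its nearest simulated run is 1.42 for Saturday's over amber and 1.40 for Wednesday's over blue, so each new flask is its neighbour with somewhat more ligand, and I need to know how that ligand slows the clearing of substrate.

the same everywhere: left-handed substrate 0.80 M; right-handed substrate 0.80 M; catalyst 0.1 mol%
- amber: reagent 2.2 equiv; added ligand 1.2 mM; run made earlier
- blue: reagent 2.2 equiv; added ligand 4.3 mM; run made earlier
- Saturday's: reagent 2.20 equiv; added ligand 1.7 mM; time 4.0 h
- Wednesday's: reagent 2.20 equiv; added ligand 6.0 mM; time 4.0 h

- amber (time / h: left-handed product / %, right-handed product / %, left-handed substrate / %): 0.333: 21.5, 19.8, 27.6; 0.500: 26.0, 26.2, 21.7; 0.833: 33.6, 34.8, 17.9; 1.33: 38.1, 36.6, 13.1; 2.50: 43.7, 43.7, 5.5; 4.00: 45.8, 46.9, 3.8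
- blue (time / h: left-handed product / %, right-handed product / %, left-handed substrate / %): 0.667: 20.2, 18.8, 29.1; 1.33: 26.6, 28.6, 21.6; 2.00: 31.1, 33.1, 17.3; 2.50: 34.9, 35.9, 15.1; 3.00: 38.0, 39.4, 12.6; 4.00: 38.9, 41.8, 9.2

(scatter of a reading: 1 percentage point)

- catalyst is single-handed; left-handed substrate and right-handed substrate are mirror images of each other, charged as a racemate, each of them at the stated concentration
- an excess is the difference of the two amounts in percent of their sum
- an excess is below zero if the other one leads

- which one finishes higher in excess of left-handed product over right-handed product in the product ("neither" within 2 percentage points) (Saturday's / Wednesday's / neither)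
- excess of left-handed product over right-handed product in the product at the end, Saturday's
- excess of left-handed product over right-handed product in the product at the end, Wednesday's

Let x be the left-handed substrate as a fraction of both substrates charged, starting at 0.5. If it falls as dx/dt = −κx², the integrated second-order rate law makes the reciprocal of x climb from 2 with slope κ, the clearing constant. The end readings give κ = 6.08 h⁻¹ for amber and 2.22 h⁻¹ for blue. I let the reciprocal of κ rise in a straight line with ligand through these two runs, which gives Saturday's 4.75 h⁻¹ and, carried beyond blue, Wednesday's clearing constant κ_W 1.64 h⁻¹. Saturday's therefore clears faster than Wednesday's, and after 4.0 h I expect 4.76% of left-handed substrate in Saturday's and 11.7% in Wednesday's.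

The excess is a separate matter. Amber ends at −1.19% and blue at −3.59%, each built from two readings with a scatter of 1 percentage point, so I commit to excesses near zero and to neither flask leading. The forecast gives −0.3% for Saturday's and −2.2% for Wednesday's: “The gap is under 2 points, so neither.”

The flask gives 0.0344% for Saturday's and 0.0779% for Wednesday's, so the answer is neither.

    reagent + catalyst + left-handed substrate → catalyst + left-handed product (k = 79.0 M⁻² min⁻¹)
    reagent + catalyst + right-handed substrate → catalyst + right-handed product (k = 34.0 M⁻² min⁻¹)
    left-handed substrate ⇌ right-handed substrate (k = 0.0870 min⁻¹)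
    catalyst + added ligand ⇌ idle complex, settled at all times (K = 870 M⁻¹)
    left-handed product ⇌ right-handed product (k = 0.300 min⁻¹)
    reagent ⇌ dormant form (K = 0.280, k = 0.190 min⁻¹)

With the interconversion of left-handed product and right-handed product struck out both ways, Saturday's excess would stand at 37.0%, more than the flask's 0.0344%, and the forecast would then be wrong. Put to use again, κ_W gives 11.7% of left-handed substrate at 4.0 h, where Wednesday's holds 12.5%, and 3.76% at 15 h, where Wednesday's holds 2.93%.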